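Cuts: first the aryl–acyl bond C6–C(=O). Then the O1–C2 bond of the pyran ring (ring B), with O1 re-attached to C3, which contracts ring B to a 2-isopropenyl-2,3-dihydrofuran. Last the C4–C4a and O1–C3 bonds of that five-membered ring, leading to isoprene and 2-iodo-5-methoxyresorcinol.
Forward: the benzene ring (ring A) is bought as 5-methoxyresorcinol. Iodination and a diene heteroannulation close the five-membered O-ring, and a palladium-catalysed isomerisation expands it to the 2,2-dimethyl-2H-pyran. MOM protection, lithiation at C6 and acylation by a Weinreb amide join the C9 side chain, and one acidic step frees both hydroxyl groups.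
Enabling feature: O1–C2(Me2)–C3=C4–C4a is an allylic aryl ether conjugated with ring A. It is a hydroalkoxylation adduct of the same 1-aryl-3-methylbuta-1,3-diene as its five-membered isomer, so the two rings can interconvert through η3-allylpalladium species with the conjugated six-membered ring as the end point. C4a lies between the oxygen-bearing C5 and C8a, which are symmetry-equivalent at the ring-opened stage, so no linear/angular problem arises.
Stereochemistry: the only stereocentre, the (S)-carbinol carbon, is bought with ethyl (S)-3-hydroxy-3-phenylpropanoate and no bond to it is broken afterwards. The transient C2 centre of the dihydrobenzofuran is racemic and vanishes in the key step.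

Key step: step 3

Remark: the descriptor in the SMILES is read as the (S)-carbinol (O > phenyl > CH2 > H). Chromene numbering (O1, C2, C3, C4, C4a, C5–C8, C8a) is used throughout, and catalyst-bound organopalladium species are described in words only.

Step 1
Reactants: 1 5-methoxyresorcinol (5-methoxybenzene-1,3-diol)
Product: 2 2-iodo-5-methoxybenzene-1,3-diol
Conditions: I2 (1.0 equiv), NaHCO3 (1.1 equiv), H2O, 0 °C to rt
Reagents that add atoms: iodine, II
Why: Electrophilic aromatic iodination under the aqueous hydrogencarbonate conditions that take resorcinol and orcinol to their 2-iodo derivatives should place iodine between the two hydroxyl groups, and the mirror symmetry of 1 leaves only one such position.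

Step 2
Reactants: 2 2-iodo-5-methoxybenzene-1,3-diol; 3 isoprene (2-methylbuta-1,3-diene, excess)
Product: 4 rac-6-methoxy-2-(prop-1-en-2-yl)-2,3-dihydro-1-benzofuran-4-ol
Conditions: Pd(OAc)2 (5 mol %), n-Bu4NCl (1 equiv), Na2CO3, DMF, 80 °C, sealed tube
Reagents that add atoms: none
Why: Larock heteroannulation of a 1,3-diene, in which zerovalent palladium formed in situ inserts into the C–I bond, the aryl group adds to the CH2 terminus of the less substituted double bond of isoprene, and one of the two equivalent ortho phenoxides closes the ring by 5-exo attack on the inner terminus of the η3-allyl complex; the new centre C2 forms as a racemate, which does not matter because step 3 turns it into an sp2 carbon.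

Step 3
Reactants: 4 rac-6-methoxy-2-(prop-1-en-2-yl)-2,3-dihydro-1-benzofuran-4-ol
Product: 6 7-methoxy-2,2-dimethyl-2H-chromen-5-ol, via dienylresorcinol 5 (not isolated)
Conditions: Pd(PPh3)4 (5 mol %), degassed toluene (dilute), 100 °C
Reagents that add atoms: none
Why: Proposed new method: zerovalent palladium ionises the allylic O1–C2 bond of 4 (Tsuji–Trost oxidative addition of an allyl aryl ether), β-hydride elimination of a benzylic C3–H gives a palladium hydride and dienylresorcinol 5, and re-addition of the hydride to the terminal =CH2 gives the 1-aryl-3,3-dimethyl-η3-allyl complex, whose tertiary terminus is captured by an ortho phenoxide, so that the former isopropenyl carbon is inserted between O1 and the old C2 and the five-membered ring becomes the six-membered 2H-pyran. The closest known reaction types are the palladium-catalysed 1,4-elimination of allyl aryl ethers to 1,3-dienes, the reversible palladium-catalysed hydroalkoxylation of 1,3-dienes by phenols and the palladium-catalysed O-tert-prenylation of phenols, which cover every elementary step, so that only their combination into a ring expansion of a 2-alkenyl-2,3-dihydrobenzofuran is new. Ring B closes by 6-endo attack of oxygen on the allyl terminus after η3–η1–η3 isomerisation has turned the aryl group into the anti position, whereas attack at the benzylic terminus would give a four-membered ring and is not viable. No stereocentre is created, and the racemic C2 centre of 4 becomes the sp2 carbon C3 of 6. The step needs positional selectivity among the five-, six- and seven-membered cyclic ethers that the two η3-allyl complexes can give, and this should be secured thermodynamically, because all steps are reversible and only 6 combines a C3=C4 bond conjugated with the electron-rich ring A, a branched tertiary ether carbon and an unstrained ring. Selectivity between the two phenolic oxygens is not needed because the mirror plane of 5 makes them equivalent, and drift to the 2-isopropylbenzofuran isomer should be held back by working without added acid, since that path needs a tertiary alkylpalladium species.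

Step 4
Reactants: 6 7-methoxy-2,2-dimethyl-2H-chromen-5-ol
Product: 7 7-methoxy-5-(methoxymethoxy)-2,2-dimethyl-2H-chromene
Conditions: MOMCl, i-Pr2NEt, CH2Cl2, 0 °C to rt
Reagents that add atoms: chloromethyl methyl ether (MOMCl), COCCl
Why: O-alkylation of the phenol by the reactive α-chloro ether (Williamson-type acetal formation) masks the acidic proton and installs the directing group for step 7, and the chromene is inert to these conditions.

Step 5
Reactants: 8 ethyl (S)-3-hydroxy-3-phenylpropanoate
Product: 9 ethyl (S)-3-[(tert-butyldimethylsilyl)oxy]-3-phenylpropanoate
Conditions: TBSCl, imidazole, DMF, rt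
Reagents that add atoms: tert-butyldimethylsilyl chloride (TBSCl), CC(C)(C)[Si](C)(C)Cl
Why: Imidazole-promoted silylation of the secondary alcohol forms only an O–Si bond, so the purchased (S)-centre is kept.

Step 6
Reactants: 9 ethyl (S)-3-[(tert-butyldimethylsilyl)oxy]-3-phenylpropanoate
Product: 10 (S)-3-[(tert-butyldimethylsilyl)oxy]-N-methoxy-N-methyl-3-phenylpropanamide
Conditions: MeNH(OMe)·HCl, i-PrMgCl, THF, −20 to 0 °C; aq NH4Cl
Reagents that add atoms: N,O-dimethylhydroxylamine hydrochloride, CNOC.Cl
Why: Aminolysis of the ester by the chloromagnesium amide made in situ (standard Weinreb amide synthesis) should run at low temperature without β-elimination of the silyloxy group, and the stereocentre is not α to the carbonyl group and stays untouched.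

Step 7
Reactants: 7 7-methoxy-5-(methoxymethoxy)-2,2-dimethyl-2H-chromene; 10 (S)-3-[(tert-butyldimethylsilyl)oxy]-N-methoxy-N-methyl-3-phenylpropanamide
Product: 12 (S)-3-[(tert-butyldimethylsilyl)oxy]-1-[7-methoxy-5-(methoxymethoxy)-2,2-dimethyl-2H-chromen-6-yl]-3-phenylpropan-1-one, via aryllithium 11 (not isolated)
Conditions: n-BuLi, TMEDA, THF, 0 °C; then 10, −78 to 0 °C; aq NH4Cl
Reagents that add atoms: n-butyllithium, [Li]CCCC (gives the lithium of 11 only; no atom of it stays in 12)
Why: Directed ortho-metalation followed by the Weinreb ketone synthesis, in which C6–H lies between two alkoxy groups and next to the chelating MOM acetal, which should steer n-BuLi there in preference to C8–H, while the N-methoxy-N-methyl amide acylates the aryllithium once only and carries the (S)-centre in unchanged.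

Step 8
Reactants: 12 (S)-3-[(tert-butyldimethylsilyl)oxy]-1-[7-methoxy-5-(methoxymethoxy)-2,2-dimethyl-2H-chromen-6-yl]-3-phenylpropan-1-one
Product: 13 (S)-3-hydroxy-1-(5-hydroxy-7-methoxy-2,2-dimethyl-2H-chromen-6-yl)-3-phenylpropan-1-one (target)
Conditions: 3 M aq HCl, THF, rt
Reagents that add atoms: none
Why: Acid-catalysed hydrolysis of an acetal and a silyl ether in one operation, in which the MOM ether ortho to the ketone is especially labile because the released phenol is held by the carbonyl group in a hydrogen bond, the secondary TBS ether should fall under the same mild conditions, and only O–C(acetal) and O–Si bonds break, so the (S)-centre keeps its configuration.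

Compound list
1 | 5-methoxyresorcinol | COc1cc(O)cc(O)c1 | starting material
2 | 2-iodo-5-methoxybenzene-1,3-diol | COc1cc(O)c(I)c(O)c1 | intermediate
3 | isoprene | C=CC(C)=C | starting material
4 | rac-6-methoxy-2-(prop-1-en-2-yl)-2,3-dihydro-1-benzofuran-4-ol (racemate, C2 undefined) | COc1cc(O)c2CC(Oc2c1)C(C)=C | intermediate
5 | 5-methoxy-2-[(1E)-3-methylbuta-1,3-dien-1-yl]benzene-1,3-diol (not isolated) | COc1cc(O)c(/C=C/C(C)=C)c(O)c1 | intermediate
6 | 7-methoxy-2,2-dimethyl-2H-chromen-5-ol | COc1cc(O)c2C=CC(C)(C)Oc2c1 | intermediate
7 | 7-methoxy-5-(methoxymethoxy)-2,2-dimethyl-2H-chromene | COCOc1cc(OC)cc2OC(C)(C)C=Cc12 | intermediate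
8 | ethyl (S)-3-hydroxy-3-phenylpropanoate | CCOC(=O)C[C@H](O)c1ccccc1 | starting material
9 | ethyl (S)-3-[(tert-butyldimethylsilyl)oxy]-3-phenylpropanoate | CCOC(=O)C[C@H](O[Si](C)(C)C(C)(C)C)c1ccccc1 | intermediate
10 | (S)-3-[(tert-butyldimethylsilyl)oxy]-N-methoxy-N-methyl-3-phenylpropanamide | CON(C)C(=O)C[C@H](O[Si](C)(C)C(C)(C)C)c1ccccc1 | intermediate
11 | [7-methoxy-5-(methoxymethoxy)-2,2-dimethyl-2H-chromen-6-yl]lithium (not isolated) | [Li]c1c(OC)cc2OC(C)(C)C=Cc2c1OCOC | intermediate
12 | (S)-3-[(tert-butyldimethylsilyl)oxy]-1-[7-methoxy-5-(methoxymethoxy)-2,2-dimethyl-2H-chromen-6-yl]-3-phenylpropan-1-one | COCOc1c(C(=O)C[C@H](O[Si](C)(C)C(C)(C)C)c2ccccc2)c(OC)cc2OC(C)(C)C=Cc12 | intermediate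
13 | (S)-3-hydroxy-1-(5-hydroxy-7-methoxy-2,2-dimethyl-2H-chromen-6-yl)-3-phenylpropan-1-one | COc1cc2c(c(O)c1C(=O)C[C@H](O)c1ccccc1)C=CC(C)(C)O2 | target

Total step count: 8. Longest linear sequence: 6 (steps 1, 2, 3, 4, 7, 8).

Steps most likely to fail

1. Step 3. The isomerisation may stall at the ring-opened stage. The electron-rich ring may be C-allylated by the η3-allyl complexes, which would cause oligomerisation, or hydride migration may drain material into the aromatic furan manifold.
The fallback sets out from 4 and comes back at 6, using known chemistry only. The allylic C–O bond of 4 is cleaved reductively with Pd(PPh3)4 and NaBH4 in THF. This is the palladium-catalysed hydride cleavage of allyl aryl ethers, with hydride delivered to the unhindered CH2 terminus, and it gives the prenylresorcinol 5-methoxy-2-(3-methylbut-2-en-1-yl)benzene-1,3-diol F1. F1 is then cyclodehydrogenated with DDQ in benzene by hydride abstraction to the o-quinone methide and oxa-6π electrocyclisation, the classical conversion of o-prenylphenols into 2,2-dimethylchromenes. The two hydroxyl groups of F1 are again equivalent.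

2. Step 7. Lithiation may take place in part at C8. The hindered aryllithium may also deprotonate the amide next to the carbonyl group, with loss of silanolate.
The fallback sets out from 6 and comes back at 11, replacing C–H deprotonation by halogen–metal exchange on a regiodefined bromide. The free phenol 6 is brominated with NBS and catalytic i-Pr2NH in CH2Cl2 (amine-catalysed ortho-bromination of phenols, with C6 as the only free ortho position) to give 6-bromo-7-methoxy-2,2-dimethyl-2H-chromen-5-ol F2. MOMCl and i-Pr2NEt then give 6-bromo-7-methoxy-5-(methoxymethoxy)-2,2-dimethyl-2H-chromene F3. Bromine–lithium exchange with n-BuLi in THF at −78 °C delivers 11 free of positional isomers and at a temperature at which acylation by 10 should outrun proton transfer.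

3. Step 8. The aqueous acid may cause loss of water from the aldol unit, followed by oxa-Michael closure of the freed phenol onto the enone. Ionisation at the benzylic carbon would erode the enantiomeric purity.
The fallback sets out from 12 and comes back at 13 by an orthogonal two-stage unmasking, in which the carbinol stays silylated while the acetal is removed and no aqueous mineral acid is used. The activated aryl MOM ether is cleaved on NaHSO4·SiO2 in CH2Cl2 at rt (heterogeneous cleavage selective for phenolic MOM ethers) to give (S)-3-[(tert-butyldimethylsilyl)oxy]-1-(5-hydroxy-7-methoxy-2,2-dimethyl-2H-chromen-6-yl)-3-phenylpropan-1-one F4. The silyl ether of F4 is then removed with HF·pyridine buffered with pyridine in THF at 0 °C.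

Further compounds
F1 | step 3 | 5-methoxy-2-(3-methylbut-2-en-1-yl)benzene-1,3-diol | COc1cc(O)c(CC=C(C)C)c(O)c1
F2 | step 7 | 6-bromo-7-methoxy-2,2-dimethyl-2H-chromen-5-ol | COc1cc2OC(C)(C)C=Cc2c(O)c1Br
F3 | step 7 | 6-bromo-7-methoxy-5-(methoxymethoxy)-2,2-dimethyl-2H-chromene | COCOc1c(Br)c(OC)cc2OC(C)(C)C=Cc12
F4 | step 8 | (S)-3-[(tert-butyldimethylsilyl)oxy]-1-(5-hydroxy-7-methoxy-2,2-dimethyl-2H-chromen-6-yl)-3-phenylpropan-1-one | COc1cc2OC(C)(C)C=Cc2c(O)c1C(=O)C[C@H](O[Si](C)(C)C(C)(C)C)c1ccccc1
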